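The route rests on cutting the C2–C3 bond of the dihydrofuran (ring B). C3 is benzylic to ring A, and its acetate is an acetyl group plus one inserted oxygen. C2–H sits alpha to O1, so an aryl(acetyl)carbenoid at C3 can insert into an ArO–CH2 hydrogen. In one operation the key step closes ring B, forms C2–C3, sets C2 by catalyst control and, after DBU equilibration, sets C3 trans. Its precursor is a 5-bromo-2-alkoxyphenyl diazoacetone. The ether arm carries the acrolein unit as a symmetric 1,3-diol, held as a fluoride-labile di-tert-butylsilylene because both benzylic esters made later are acid-sensitive.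

Key step: step 6

Assumption: the sense of induction of the PTTL ligand on a diazoketone of this type has to be found by experiment. The S series is written; Rh2(R-PTTL)4 (from D-tert-leucine) replaces it if the S series favours 2R.

Step 1
Reactants: 1 2-(hydroxymethyl)propane-1,3-diol
Product: 2 (2,2-di-tert-butyl-1,3,2-dioxasilinan-5-yl)methanol
Conditions: t-Bu2Si(OTf)2 (1.0 equiv), 2,6-lutidine, DMF, −40 → 0 °C
Reagents that add atoms: di-tert-butylsilyl bis(trifluoromethanesulfonate), CC(C)(C)[Si](OS(=O)(=O)C(F)(F)F)(OS(=O)(=O)C(F)(F)F)C(C)(C)C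
Why: Silylene protection of a 1,3-diol: after the first Si–O bond forms, closure to the six-membered dioxasilinane is intramolecular and outruns any second silylation, so two of the three equivalent CH2OH groups are tied up and one stays free in an achiral, mirror-symmetric ring.

Step 2
Reactants: 3 (5-bromo-2-hydroxyphenyl)acetic acid
Product: 4 2-(5-bromo-2-hydroxyphenyl)-N-methoxy-N-methylacetamide
Conditions: MeNHOMe·HCl, EDC·HCl, N-methylmorpholine, CH2Cl2, 0 °C → rt
Reagents that add atoms: N,O-dimethylhydroxylamine hydrochloride, CNOC.Cl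
Why: Carbodiimide amide coupling to a Weinreb amide: should the neighbouring phenol intercept the activated acid, the resulting benzofuran-2(3H)-one is itself an aryl ester that the amine opens to the same amide, so the phenol needs no protection.

Step 3
Reactants: 4 2-(5-bromo-2-hydroxyphenyl)-N-methoxy-N-methylacetamide; 2 (2,2-di-tert-butyl-1,3,2-dioxasilinan-5-yl)methanol
Product: 5 2-{5-bromo-2-[(2,2-di-tert-butyl-1,3,2-dioxasilinan-5-yl)methoxy]phenyl}-N-methoxy-N-methylacetamide
Conditions: PPh3, DIAD, THF, 0 °C → rt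
Reagents that add atoms: none
Why: Mitsunobu etherification: the acidic bromophenol protonates the betaine and its phenoxide displaces the oxyphosphonium group of the unhindered primary alcohol by SN2 under neutral conditions that leave amide, aryl bromide and silylene alone.

Step 4
Reactants: 5 2-{5-bromo-2-[(2,2-di-tert-butyl-1,3,2-dioxasilinan-5-yl)methoxy]phenyl}-N-methoxy-N-methylacetamide
Product: 6 1-{5-bromo-2-[(2,2-di-tert-butyl-1,3,2-dioxasilinan-5-yl)methoxy]phenyl}propan-2-one
Conditions: MeMgBr, THF, −10 → 0 °C; then H2O (NH4Cl-buffered)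
Reagents that add atoms: methylmagnesium bromide, C[Mg]Br
Why: Weinreb ketone synthesis: the five-membered magnesium chelate of the tetrahedral adduct holds until the quench and so prevents a second addition, while MeMgBr at this temperature neither exchanges the aryl bromide nor attacks the shielded silicon.

Step 5
Reactants: 6 1-{5-bromo-2-[(2,2-di-tert-butyl-1,3,2-dioxasilinan-5-yl)methoxy]phenyl}propan-2-one
Product: 7 1-{5-bromo-2-[(2,2-di-tert-butyl-1,3,2-dioxasilinan-5-yl)methoxy]phenyl}-1-diazopropan-2-one (precursor of the key step)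
Conditions: p-ABSA, DBU, MeCN, 0 °C → rt
Reagents that add atoms: 4-acetamidobenzenesulfonyl azide (p-ABSA), CC(=O)Nc1ccc(cc1)S(=O)(=O)N=[N+]=[N-]
Why: Regitz diazo transfer: DBU removes a proton only from the CH2 that is flanked by aryl and acetyl groups, not from the CH3, and the enolate takes N2 from the sulfonyl azide, which is the routine entry to 1-aryl-1-diazopropan-2-ones.

Step 6
Reactants: 7 1-{5-bromo-2-[(2,2-di-tert-butyl-1,3,2-dioxasilinan-5-yl)methoxy]phenyl}-1-diazopropan-2-one
Product: 9 1-[(2S,3R)-5-bromo-2-(2,2-di-tert-butyl-1,3,2-dioxasilinan-5-yl)-2,3-dihydro-1-benzofuran-3-yl]ethan-1-one (trans), via cis ketone 8 (not isolated)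
Conditions: Rh2(S-PTTL)4 (dirhodium tetrakis[N-phthaloyl-(S)-tert-leucinate], 1 mol %), toluene, −20 °C → rt, slow addition of 7; then DBU (0.3 equiv), rt
Reagents that add atoms: none
Why: Proposed new method: The divalent rhodium dimer expels N2 from 7 to give an aryl/acetyl (donor/acceptor) carbenoid at the future C3, which inserts into one C–H bond of the ArO–CH2 group through a concerted, hydride-transfer-like three-centre transition state and so forms C2–C3. The closest known reaction type is the enantioselective intramolecular 1,5 C–H insertion of ortho-alkoxyaryl diazoacetates with chiral dirhodium carboxylates to 2,3-dihydrobenzofurans; alpha-aryl-alpha-diazoketones are established donor/acceptor carbenoid sources in asymmetric cyclopropanation, so only the pairing of this carbenoid with this insertion is new. Ring B closes by 1,5 insertion, that is through a five-membered cyclic array of C3, C3a, C7a, O1 and C2. C2 is set by the catalyst, whose phthalimide walls let only one of the two enantiotopic OCH2 hydrogens reach the carbenoid, and it should survive the base because the ring C2–O1 bond lies in the nodal plane of the C3 enolate, which blocks beta-elimination of the phenoxide. C3 is set by the substrate under thermodynamic control: DBU enolises cis ketone 8 until the acetyl group stands anti to the bulky C2 substituent. The step needs site selectivity over the tertiary C–H (1,6) and the SiOCH2 hydrogens (1,7) and chemoselectivity over Wolff rearrangement, secured by the five-membered transition state, by the O1 lone pair that activates only the OCH2 hydrogens, by the shielding tert-butyl groups, by the absence of any alkene, O–H or N–H, and by the aryl donor that tames the carbenoid.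

Step 7
Reactants: 9 1-[(2S,3R)-5-bromo-2-(2,2-di-tert-butyl-1,3,2-dioxasilinan-5-yl)-2,3-dihydro-1-benzofuran-3-yl]ethan-1-one
Product: 10 (2S,3R)-5-bromo-2-(2,2-di-tert-butyl-1,3,2-dioxasilinan-5-yl)-2,3-dihydro-1-benzofuran-3-yl acetate
Conditions: (CF3CO)2O, urea·H2O2, Na2HPO4, CH2Cl2, 0 °C → rt
Reagents that add atoms: urea–hydrogen peroxide, NC(N)=O.OO (source of the inserted oxygen, delivered as trifluoroperacetic acid, OOC(=O)C(F)(F)F, formed in the flask with trifluoroacetic anhydride)
Why: Baeyer–Villiger oxidation: in the Criegee adduct the secondary benzylic C3 migrates in preference to CH3 and with retention, so the acetate should keep 3R and the trans relation, while solid Na2HPO4 takes up CF3CO2H before it can ionise the new benzylic ester and the bromine damps attack of the peracid on ring A.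

Step 8
Reactants: 10 (2S,3R)-5-bromo-2-(2,2-di-tert-butyl-1,3,2-dioxasilinan-5-yl)-2,3-dihydro-1-benzofuran-3-yl acetate; 11 tributyl(1-ethoxyvinyl)stannane
Product: 13 (2S,3R)-5-acetyl-2-(2,2-di-tert-butyl-1,3,2-dioxasilinan-5-yl)-2,3-dihydro-1-benzofuran-3-yl acetate, via enol ether 12 (not isolated)
Conditions: PdCl2(PPh3)2 (5 mol %), toluene, 90 °C; then PPTS, THF–H2O, rt
Reagents that add atoms: water, O
Why: Stille coupling with an acetyl anion equivalent and enol ether hydrolysis: zerovalent palladium, formed from the divalent precatalyst by the stannane, inserts into C5–Br and not into the secondary benzylic acetate, and the electron-rich alpha-ethoxystyrene 12 is then protonated by PPTS far faster than the acetate ionises or the silylene hydrolyses.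

Step 9
Reactants: 13 (2S,3R)-5-acetyl-2-(2,2-di-tert-butyl-1,3,2-dioxasilinan-5-yl)-2,3-dihydro-1-benzofuran-3-yl acetate
Product: 14 (2S,3R)-2-(2,2-di-tert-butyl-1,3,2-dioxasilinan-5-yl)-5-[(1R)-1-hydroxyethyl]-2,3-dihydro-1-benzofuran-3-yl acetate
Conditions: RuCl(p-cymene)[(R,R)-TsDPEN] (1 mol %), HCO2H–Et3N (5:2), CH2Cl2, rt
Reagents that add atoms: none
Why: Noyori asymmetric transfer hydrogenation: the ruthenium hydride carrying (R,R)-TsDPEN hands H to the Si face of the aryl methyl ketone through its six-membered outer-sphere transition state, so the 1R carbinol is set by the catalyst alone (the ring centres are too remote to matter) and esters, silylene and aryl ether are not reduced.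

Step 10
Reactants: 14 (2S,3R)-2-(2,2-di-tert-butyl-1,3,2-dioxasilinan-5-yl)-5-[(1R)-1-hydroxyethyl]-2,3-dihydro-1-benzofuran-3-yl acetate; 15 angelic acid [(2Z)-2-methylbut-2-enoic acid]
Product: 17 (1R)-1-[(2S,3R)-3-acetoxy-2-(2,2-di-tert-butyl-1,3,2-dioxasilinan-5-yl)-2,3-dihydro-1-benzofuran-5-yl]ethyl (2Z)-2-methylbut-2-enoate, via mixed anhydride 16 (not isolated)
Conditions: 15, 2,4,6-Cl3C6H2COCl, Et3N, toluene, rt; then 14, 70 °C (no DMAP)
Reagents that add atoms: none
Why: Yamaguchi-type mixed-anhydride esterification run without DMAP: the alcohol attacks the unhindered angeloyl carbonyl of 16, the carbinol C–O bond is never broken so 1R is kept, and the absence of a nucleophilic catalyst shuts off the addition–elimination path that turns angelates into tiglates.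

Step 11
Reactants: 17 (1R)-1-[(2S,3R)-3-acetoxy-2-(2,2-di-tert-butyl-1,3,2-dioxasilinan-5-yl)-2,3-dihydro-1-benzofuran-5-yl]ethyl (2Z)-2-methylbut-2-enoate
Product: 18 (1R)-1-[(2S,3R)-3-acetoxy-2-(1,3-dihydroxypropan-2-yl)-2,3-dihydro-1-benzofuran-5-yl]ethyl (2Z)-2-methylbut-2-enoate
Conditions: HF·pyridine, excess pyridine, THF, 0 °C
Reagents that add atoms: none
Why: Fluoride-driven desilylation: formation of two Si–F bonds releases the 1,3-diol in a pyridine-buffered medium that should neither ionise the ortho-alkoxybenzylic C3 acetate or the para-alkoxybenzylic angelate nor move an acyl group.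

Step 12
Reactants: 18 (1R)-1-[(2S,3R)-3-acetoxy-2-(1,3-dihydroxypropan-2-yl)-2,3-dihydro-1-benzofuran-5-yl]ethyl (2Z)-2-methylbut-2-enoate
Product: 19 (1R)-1-[(2S,3R)-3-acetoxy-2-{1-hydroxy-3-[(4-methylbenzenesulfonyl)oxy]propan-2-yl}-2,3-dihydro-1-benzofuran-5-yl]ethyl (2Z)-2-methylbut-2-enoate (both epimers at the side-chain carbon)
Conditions: TsCl (1.1 equiv), Ag2O (1.5 equiv), KI (0.2 equiv), CH2Cl2, 0 °C → rt
Reagents that add atoms: 4-toluenesulfonyl chloride, Cc1ccc(cc1)S(=O)(=O)Cl
Why: Ag2O-mediated monotosylation of a symmetrical diol: the internally hydrogen-bonded, silver-coordinated diol reacts faster than the hydroxy tosylate it turns into, the medium stays essentially neutral so both esters and the Z alkene are safe, and the new side-chain stereocentre (either epimer) is erased in step 13.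

Step 13
Reactants: 19 (1R)-1-[(2S,3R)-3-acetoxy-2-{1-hydroxy-3-[(4-methylbenzenesulfonyl)oxy]propan-2-yl}-2,3-dihydro-1-benzofuran-5-yl]ethyl (2Z)-2-methylbut-2-enoate
Product: 21 (1R)-1-[(2S,3R)-3-acetoxy-2-(3-oxoprop-1-en-2-yl)-2,3-dihydro-1-benzofuran-5-yl]ethyl (2Z)-2-methylbut-2-enoate (target CNP0294391.5), via tosyloxy aldehyde 20 (not isolated)
Conditions: Dess–Martin periodinane, CH2Cl2, 0 °C → rt; then Et3N, 0 °C
Reagents that add atoms: none
Why: Dess–Martin oxidation followed by E1cB elimination: the new aldehyde acidifies the side-chain methine so that Et3N expels tosylate already at 0 °C, whereas C2–H is bonded to the alpha carbon of the enal (cross-conjugated and thus not acidified) and is syn to the C3 acetate, which leaves no easy anti elimination to the benzofuran.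

Compound list
1 | 2-(hydroxymethyl)propane-1,3-diol | OCC(CO)CO | starting material
2 | (2,2-di-tert-butyl-1,3,2-dioxasilinan-5-yl)methanol | OCC1CO[Si](C(C)(C)C)(C(C)(C)C)OC1 | intermediate
3 | (5-bromo-2-hydroxyphenyl)acetic acid | OC(=O)Cc1cc(Br)ccc1O | starting material
4 | 2-(5-bromo-2-hydroxyphenyl)-N-methoxy-N-methylacetamide | CON(C)C(=O)Cc1cc(Br)ccc1O | intermediate
5 | 2-{5-bromo-2-[(2,2-di-tert-butyl-1,3,2-dioxasilinan-5-yl)methoxy]phenyl}-N-methoxy-N-methylacetamide | CON(C)C(=O)Cc1cc(Br)ccc1OCC1CO[Si](C(C)(C)C)(C(C)(C)C)OC1 | intermediate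
6 | 1-{5-bromo-2-[(2,2-di-tert-butyl-1,3,2-dioxasilinan-5-yl)methoxy]phenyl}propan-2-one | CC(=O)Cc1cc(Br)ccc1OCC1CO[Si](C(C)(C)C)(C(C)(C)C)OC1 | intermediate
7 | 1-{5-bromo-2-[(2,2-di-tert-butyl-1,3,2-dioxasilinan-5-yl)methoxy]phenyl}-1-diazopropan-2-one | CC(=O)C(=[N+]=[N-])c1cc(Br)ccc1OCC1CO[Si](C(C)(C)C)(C(C)(C)C)OC1 | intermediate
8 | 1-[(2S,3S)-5-bromo-2-(2,2-di-tert-butyl-1,3,2-dioxasilinan-5-yl)-2,3-dihydro-1-benzofuran-3-yl]ethan-1-one (cis) | CC(C)(C)[Si]1(C(C)(C)C)OCC(CO1)[C@@H]1Oc2ccc(Br)cc2[C@@H]1C(C)=O | intermediate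
9 | 1-[(2S,3R)-5-bromo-2-(2,2-di-tert-butyl-1,3,2-dioxasilinan-5-yl)-2,3-dihydro-1-benzofuran-3-yl]ethan-1-one (trans) | CC(C)(C)[Si]1(C(C)(C)C)OCC(CO1)[C@@H]1Oc2ccc(Br)cc2[C@H]1C(C)=O | intermediate
10 | (2S,3R)-5-bromo-2-(2,2-di-tert-butyl-1,3,2-dioxasilinan-5-yl)-2,3-dihydro-1-benzofuran-3-yl acetate | CC(C)(C)[Si]1(C(C)(C)C)OCC(CO1)[C@@H]1Oc2ccc(Br)cc2[C@H]1OC(C)=O | intermediate
11 | tributyl(1-ethoxyvinyl)stannane | CCCC[Sn](CCCC)(CCCC)C(=C)OCC | starting material
12 | (2S,3R)-2-(2,2-di-tert-butyl-1,3,2-dioxasilinan-5-yl)-5-(1-ethoxyethenyl)-2,3-dihydro-1-benzofuran-3-yl acetate | CC(C)(C)[Si]1(C(C)(C)C)OCC(CO1)[C@@H]1Oc2ccc(C(=C)OCC)cc2[C@H]1OC(C)=O | intermediate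
13 | (2S,3R)-5-acetyl-2-(2,2-di-tert-butyl-1,3,2-dioxasilinan-5-yl)-2,3-dihydro-1-benzofuran-3-yl acetate | CC(C)(C)[Si]1(C(C)(C)C)OCC(CO1)[C@@H]1Oc2ccc(C(C)=O)cc2[C@H]1OC(C)=O | intermediate
14 | (2S,3R)-2-(2,2-di-tert-butyl-1,3,2-dioxasilinan-5-yl)-5-[(1R)-1-hydroxyethyl]-2,3-dihydro-1-benzofuran-3-yl acetate | CC(C)(C)[Si]1(C(C)(C)C)OCC(CO1)[C@@H]1Oc2ccc([C@@H](C)O)cc2[C@H]1OC(C)=O | intermediate
15 | angelic acid, (2Z)-2-methylbut-2-enoic acid | C/C=C(/C)C(=O)O | starting material
16 | (2Z)-2-methylbut-2-enoic 2,4,6-trichlorobenzoic anhydride | C/C=C(/C)C(=O)OC(=O)c1c(Cl)cc(Cl)cc1Cl | intermediate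
17 | (1R)-1-[(2S,3R)-3-acetoxy-2-(2,2-di-tert-butyl-1,3,2-dioxasilinan-5-yl)-2,3-dihydro-1-benzofuran-5-yl]ethyl (2Z)-2-methylbut-2-enoate | CC(C)(C)[Si]1(C(C)(C)C)OCC(CO1)[C@@H]1Oc2ccc([C@@H](C)OC(=O)/C(C)=C\C)cc2[C@H]1OC(C)=O | intermediate
18 | (1R)-1-[(2S,3R)-3-acetoxy-2-(1,3-dihydroxypropan-2-yl)-2,3-dihydro-1-benzofuran-5-yl]ethyl (2Z)-2-methylbut-2-enoate | OCC(CO)[C@@H]1Oc2ccc([C@@H](C)OC(=O)/C(C)=C\C)cc2[C@H]1OC(C)=O | intermediate
19 | (1R)-1-[(2S,3R)-3-acetoxy-2-{1-hydroxy-3-[(4-methylbenzenesulfonyl)oxy]propan-2-yl}-2,3-dihydro-1-benzofuran-5-yl]ethyl (2Z)-2-methylbut-2-enoate, both epimers at the side-chain carbon | Cc1ccc(cc1)S(=O)(=O)OCC(CO)[C@@H]1Oc2ccc([C@@H](C)OC(=O)/C(C)=C\C)cc2[C@H]1OC(C)=O | intermediate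
20 | (1R)-1-[(2S,3R)-3-acetoxy-2-{1-[(4-methylbenzenesulfonyl)oxy]-3-oxopropan-2-yl}-2,3-dihydro-1-benzofuran-5-yl]ethyl (2Z)-2-methylbut-2-enoate, both epimers at the side-chain carbon | Cc1ccc(cc1)S(=O)(=O)OCC(C=O)[C@@H]1Oc2ccc([C@@H](C)OC(=O)/C(C)=C\C)cc2[C@H]1OC(C)=O | intermediate
21 | (1R)-1-[(2S,3R)-3-acetoxy-2-(3-oxoprop-1-en-2-yl)-2,3-dihydro-1-benzofuran-5-yl]ethyl (2Z)-2-methylbut-2-enoate | C=C(C=O)[C@@H]1Oc2ccc([C@@H](C)OC(=O)/C(C)=C\C)cc2[C@H]1OC(C)=O | target

Total step count: 13.
Longest linear sequence: 12 steps (3 → 21 through steps 2–13). The branch 1 → 2 adds one step and joins at step 3.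

Steps most likely to fail

1. Step 6. Three things may go wrong:
- The carbenoid may rearrange (Wolff) or dimerise faster than it inserts.
- The catalyst may discriminate poorly between the two enantiotopic hydrogens.
- The cis and trans insertion channels may differ in their sense at C2, so that the equilibration lowers the enantiomeric purity.

The fallback uses only known chemistry. It sets out from 3 and 2 and comes back at 9. The insertion is run on the diazoacetate, the substrate class for which it is established, and the acetyl group is built afterwards. Acid 3 is esterified (MeOH, cat. H2SO4) to methyl (5-bromo-2-hydroxyphenyl)acetate F1. Mitsunobu etherification with 2 gives methyl {5-bromo-2-[(2,2-di-tert-butyl-1,3,2-dioxasilinan-5-yl)methoxy]phenyl}acetate F2, and p-ABSA/DBU gives the corresponding methyl aryl(diazo)acetate F3. Rh2(S-PTTL)4 in toluene at low temperature should give the cis methyl (2S,3S)-dihydrobenzofuran-3-carboxylate F4. Catalytic NaOMe in MeOH equilibrates it to the trans methyl (2S,3R)-carboxylate F5. MeNHOMe·HCl with i-PrMgCl converts this into the trans Weinreb amide F6, and MeMgBr leads back to 9.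

2. Step 10. Three things may go wrong:
- The activated angeloyl unit may isomerise from Z to E.
- Acylation may be too slow at the temperature that the alkene geometry tolerates.
- The para-alkoxybenzylic alcohol may ionise, with erosion of the 1R configuration.

The fallback sets out from 14 and comes back at 17. The Z alkene is built on the ester instead of being carried through a carboxyl activation. Alcohol 14 is coupled (EDC, cat. DMAP, 0 °C) with 2-[bis(2,2,2-trifluoroethoxy)phosphoryl]propanoic acid to the phosphonopropanoate ester F7. A Still–Gennari olefination (KN(SiMe3)2, 18-crown-6, THF, −78 °C, then acetaldehyde) should then give 17 under kinetic Z control. One equivalent of base is consumed by the far more acidic phosphonate, so the acetate is left alone.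

3. Step 12. The second hydroxyl may be tosylated competitively, or the hindered diol may convert slowly. Either drains material before the last step.

The fallback sets out from 18 and comes back at 21. The differentiation of the two arms is made structural instead of kinetic. Trimethyl orthoacetate with cat. PPTS in CH2Cl2 ties both hydroxyls into the cyclic orthoacetate F8. Added water opens it to the monoacetate F9, since only one acyl group is available per diol. Dess–Martin oxidation gives the beta-acetoxy aldehyde F10, and Et3N (briefly DBU at 0 °C if needed) expels acetate by E1cB to give 21.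

Further compounds
F1 | step 6 | methyl (5-bromo-2-hydroxyphenyl)acetate | COC(=O)Cc1cc(Br)ccc1O
F2 | step 6 | methyl {5-bromo-2-[(2,2-di-tert-butyl-1,3,2-dioxasilinan-5-yl)methoxy]phenyl}acetate | COC(=O)Cc1cc(Br)ccc1OCC1CO[Si](C(C)(C)C)(C(C)(C)C)OC1
F3 | step 6 | methyl {5-bromo-2-[(2,2-di-tert-butyl-1,3,2-dioxasilinan-5-yl)methoxy]phenyl}(diazo)acetate | COC(=O)C(=[N+]=[N-])c1cc(Br)ccc1OCC1CO[Si](C(C)(C)C)(C(C)(C)C)OC1
F4 | step 6 | methyl (2S,3S)-5-bromo-2-(2,2-di-tert-butyl-1,3,2-dioxasilinan-5-yl)-2,3-dihydro-1-benzofuran-3-carboxylate (cis) | CC(C)(C)[Si]1(C(C)(C)C)OCC(CO1)[C@@H]1Oc2ccc(Br)cc2[C@@H]1C(=O)OC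
F5 | step 6 | methyl (2S,3R)-5-bromo-2-(2,2-di-tert-butyl-1,3,2-dioxasilinan-5-yl)-2,3-dihydro-1-benzofuran-3-carboxylate (trans) | CC(C)(C)[Si]1(C(C)(C)C)OCC(CO1)[C@@H]1Oc2ccc(Br)cc2[C@H]1C(=O)OC
F6 | step 6 | (2S,3R)-5-bromo-2-(2,2-di-tert-butyl-1,3,2-dioxasilinan-5-yl)-N-methoxy-N-methyl-2,3-dihydro-1-benzofuran-3-carboxamide | CC(C)(C)[Si]1(C(C)(C)C)OCC(CO1)[C@@H]1Oc2ccc(Br)cc2[C@H]1C(=O)N(C)OC
F7 | step 10 | (1R)-1-[(2S,3R)-3-acetoxy-2-(2,2-di-tert-butyl-1,3,2-dioxasilinan-5-yl)-2,3-dihydro-1-benzofuran-5-yl]ethyl 2-[bis(2,2,2-trifluoroethoxy)phosphoryl]propanoate | CC(C)(C)[Si]1(C(C)(C)C)OCC(CO1)[C@@H]1Oc2ccc([C@@H](C)OC(=O)C(C)P(=O)(OCC(F)(F)F)OCC(F)(F)F)cc2[C@H]1OC(C)=O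
F8 | step 12 | (1R)-1-[(2S,3R)-3-acetoxy-2-(2-methoxy-2-methyl-1,3-dioxan-5-yl)-2,3-dihydro-1-benzofuran-5-yl]ethyl (2Z)-2-methylbut-2-enoate | COC1(C)OCC(CO1)[C@@H]1Oc2ccc([C@@H](C)OC(=O)/C(C)=C\C)cc2[C@H]1OC(C)=O
F9 | step 12 | (1R)-1-[(2S,3R)-3-acetoxy-2-(1-acetoxy-3-hydroxypropan-2-yl)-2,3-dihydro-1-benzofuran-5-yl]ethyl (2Z)-2-methylbut-2-enoate | CC(=O)OCC(CO)[C@@H]1Oc2ccc([C@@H](C)OC(=O)/C(C)=C\C)cc2[C@H]1OC(C)=O
F10 | step 12 | (1R)-1-[(2S,3R)-3-acetoxy-2-(1-acetoxy-3-oxopropan-2-yl)-2,3-dihydro-1-benzofuran-5-yl]ethyl (2Z)-2-methylbut-2-enoate | CC(=O)OCC(C=O)[C@@H]1Oc2ccc([C@@H](C)OC(=O)/C(C)=C\C)cc2[C@H]1OC(C)=O
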